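The route disconnects the aryl ether bond O1–C8a of the flavanone ring C, not the usual O1–C2 bond. The precursor is an open-chain (S)-β-hydroxy ketone whose ring A carries fluorine at C8a. Deprotonation lets the C2 alkoxide displace fluoride in an intramolecular SNAr that closes ring C in one operation without touching the C2–O bond, so the configuration is carried over intact. The step exploits the phloroglucinol pattern of ring A: C8a lies ortho to the C4 ketone (on C4a) and meta to both oxygenated carbons C5 and C7. The carbinol centre comes from copper-catalysed asymmetric borylation–oxidation of a chalcone assembled by Suzuki coupling and aldol condensation.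

Key step: step 10

Assumption: ring and atom labels (ring A, ring C, C2, C4, C4a, C8a) follow flavanone numbering of the dihydro unit; the biaryl axis is taken as freely rotating; acacetin, 3-bromo-4-hydroxybenzaldehyde and 5-fluororesorcinol are taken as commercial; the facial sense of the Josiphos–copper catalyst in step 9 is assigned by analogy with β-aryl enones and cinnamates, and the antipodal ligand is used should the opposite carbinol form.

Step 1
Reactants: 1 acacetin (5,7-dihydroxy-2-(4-methoxyphenyl)-4H-chromen-4-one)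
Product: 2 5,7-bis(methoxymethoxy)-2-(4-methoxyphenyl)-4H-chromen-4-one
Conditions: NaH (2.5 equiv), MOMCl (2.6 equiv), DMF, 0 °C to rt
Reagents that add atoms: chloromethyl methyl ether (MOMCl), COCCl
Why: Williamson-type O-alkylation of both phenoxides, NaH being strong enough to break the hydrogen bond of the 5-OH to the C4 carbonyl, and masking both hydroxyls steers the following iodination to C8.

Step 2
Reactants: 2 5,7-bis(methoxymethoxy)-2-(4-methoxyphenyl)-4H-chromen-4-one
Product: 3 8-iodo-5,7-bis(methoxymethoxy)-2-(4-methoxyphenyl)-4H-chromen-4-one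
Conditions: N-iodosuccinimide (1.1 equiv), DMF, rt to 50 °C, dark
Reagents that add atoms: N-iodosuccinimide, O=C1CCC(=O)N1I
Why: Electrophilic aromatic iodination, which in 5,7-dialkoxyflavones should go to C8 because C6 is flanked by two alkoxy groups, under neutral conditions that keep the MOM acetals.

Step 3
Reactants: 4 3-bromo-4-hydroxybenzaldehyde
Product: 5 3-bromo-4-(methoxymethoxy)benzaldehyde
Conditions: NaH (1.1 equiv), MOMCl (1.2 equiv), THF–DMF, 0 °C
Reagents that add atoms: chloromethyl methyl ether (MOMCl), COCCl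
Why: Williamson-type O-alkylation of the phenoxide, the aldehyde having no enolisable position.

Step 4
Reactants: 5 3-bromo-4-(methoxymethoxy)benzaldehyde
Product: 6 4-(methoxymethoxy)-3-(4,4,5,5-tetramethyl-1,3,2-dioxaborolan-2-yl)benzaldehyde
Conditions: B2pin2 (1.2 equiv), Pd(dppf)Cl2 (3 mol%), KOAc (3 equiv), 1,4-dioxane, 90 °C
Reagents that add atoms: bis(pinacolato)diboron, CC1(C)OB(OC1(C)C)B1OC(C)(C)C(C)(C)O1
Why: Miyaura borylation of the aryl bromide, in which the weak acetate base tolerates the aldehyde and prevents homocoupling.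

Step 5
Reactants: 3 8-iodo-5,7-bis(methoxymethoxy)-2-(4-methoxyphenyl)-4H-chromen-4-one; 6 4-(methoxymethoxy)-3-(4,4,5,5-tetramethyl-1,3,2-dioxaborolan-2-yl)benzaldehyde
Product: 7 3-[5,7-bis(methoxymethoxy)-2-(4-methoxyphenyl)-4-oxo-4H-chromen-8-yl]-4-(methoxymethoxy)benzaldehyde
Conditions: Pd(OAc)2 (5 mol%), SPhos (10 mol%), K3PO4 (3 equiv), toluene–H2O, 90 °C
Reagents that add atoms: none
Why: Suzuki–Miyaura coupling with a bulky biarylphosphine suited to tri-ortho-substituted biaryls, placed before any stereocenter exists so that hot aqueous base is harmless.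

Step 6
Reactants: 8 5-fluororesorcinol (5-fluorobenzene-1,3-diol)
Product: 10 1-(2-fluoro-4,6-dihydroxyphenyl)ethan-1-one, via ketiminium chloride 9 (not isolated)
Conditions: MeCN (1.5 equiv), ZnCl2 (0.3 equiv), HCl (g), Et2O, 0 °C; then H2O, 90 °C
Reagents that add atoms: acetonitrile, CC#N; water, O
Why: Hoesch acylation, in which the nitrilium electrophile attacks the carbon ortho to one hydroxyl and para to the other (next to fluorine) and not the carbon between the two hydroxyls, and hydrolysis of the ketiminium salt gives the methyl ketone with fluorine ortho to the acetyl group.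

Step 7
Reactants: 10 1-(2-fluoro-4,6-dihydroxyphenyl)ethan-1-one
Product: 11 1-[2-fluoro-4,6-bis(methoxymethoxy)phenyl]ethan-1-one
Conditions: NaH (2.3 equiv), MOMCl (2.4 equiv), DMF, 0 °C to rt
Reagents that add atoms: chloromethyl methyl ether (MOMCl), COCCl
Why: Williamson-type O-alkylation of both phenoxides (the chelated one included), which removes the acidic phenols that would otherwise deactivate ring A toward the later SNAr.

Step 8
Reactants: 7 3-[5,7-bis(methoxymethoxy)-2-(4-methoxyphenyl)-4-oxo-4H-chromen-8-yl]-4-(methoxymethoxy)benzaldehyde; 11 1-[2-fluoro-4,6-bis(methoxymethoxy)phenyl]ethan-1-one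
Product: 13 (2E)-3-{3-[5,7-bis(methoxymethoxy)-2-(4-methoxyphenyl)-4-oxo-4H-chromen-8-yl]-4-(methoxymethoxy)phenyl}-1-[2-fluoro-4,6-bis(methoxymethoxy)phenyl]prop-2-en-1-one, via racemic aldol adduct 12 (not isolated)
Conditions: KOH (5 equiv), EtOH–THF, rt
Reagents that add atoms: none
Why: Claisen–Schmidt aldol condensation, in which the methyl ketone enolate adds to the non-enolisable aldehyde and E1cB loss of water gives the thermodynamically favoured E-enone.

Step 9
Reactants: 13 the (2E)-chalcone of step 8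
Product: 15 (3S)-3-{3-[5,7-bis(methoxymethoxy)-2-(4-methoxyphenyl)-4-oxo-4H-chromen-8-yl]-4-(methoxymethoxy)phenyl}-1-[2-fluoro-4,6-bis(methoxymethoxy)phenyl]-3-hydroxypropan-1-one, via beta-boryl ketone 14 (not isolated)
Conditions: CuCl (5 mol%), NaOtBu (10 mol%), (R)-1-[(SP)-2-(diphenylphosphino)ferrocenyl]ethyldicyclohexylphosphine (Josiphos, 5 mol%), B2pin2 (1.2 equiv), MeOH (2 equiv), THF, rt; then NaBO3·4H2O, THF–H2O, rt
Reagents that add atoms: bis(pinacolato)diboron, CC1(C)OB(OC1(C)C)B1OC(C)(C)C(C)(C)O1 (boryl group of 14); sodium perborate tetrahydrate, O.O.O.O.O.O.[Na+].[Na+].O[B-]1(O)OO[B-](O)(O)OO1 (hydroxyl oxygen of 15)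
Why: Copper-catalysed asymmetric conjugate borylation of the enone places boron on the benzylic β-carbon with the face chosen by the chiral Josiphos–copper boryl complex (catalyst control), and perborate oxidation replaces C–B by C–O with retention to give the (S)-carbinol, while the β,β-disubstituted flavone enone should stay untouched.

Step 10
Reactants: 15 the (3S)-β-hydroxy ketone of step 9
Product: 16 (2S)-2-{3-[5,7-bis(methoxymethoxy)-2-(4-methoxyphenyl)-4-oxo-4H-chromen-8-yl]-4-(methoxymethoxy)phenyl}-5,7-bis(methoxymethoxy)-2,3-dihydro-4H-chromen-4-one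
Conditions: KN(SiMe3)2 (1.0 equiv), THF, −78 to −20 °C; AcOH, −20 °C
Reagents that add atoms: none
Why: The base deprotonates the C2 hydroxyl and the alkoxide adds to C8a to give a Meisenheimer anion whose charge rests on C4a and the C4 carbonyl (also on C6 and C8, never on the oxygen-bearing C5 and C7), after which fluoride is expelled. The closest known reaction type is the intramolecular SNAr O-arylation of alkoxides on ortho-fluoroaryl ketones used to make chroman-4-ones and xanthones. Ring C closes as a six-membered ring by attack on a trigonal aromatic carbon, formally 6-exo-trig when the displaced π pair is written onto C8 and 6-endo-trig when it is written through C4a onto the C4 carbonyl, both allowed. No new stereocenter is formed: the C2–O bond is never broken, so the (S) configuration from step 9 is kept, which a reversible O1–C2 closure by oxa-Michael addition could not guarantee. The step needs O-arylation to outrun retro-aldol cleavage and E1cB dehydration, and it must not leave the base-labile flavanone in contact with base. One equivalent of base at low temperature in an aprotic solvent, consumed as KF, together with fast six-membered closure onto the only carbon that bears a leaving group, should secure this.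

Step 11
Reactants: 16 the (2S)-penta-MOM flavanone of step 10
Product: 17 2,3-dihydropodocarpusflavone A, (2S)-2-{3-[5,7-dihydroxy-2-(4-methoxyphenyl)-4-oxo-4H-chromen-8-yl]-4-hydroxyphenyl}-5,7-dihydroxy-2,3-dihydro-4H-chromen-4-one
Conditions: HCl (3 M in MeOH), THF, 40 °C
Reagents that add atoms: none
Why: Acid-catalysed acetal exchange removes all five MOM ethers while the aryl methyl ether is inert and the flavanone, which epimerises only through base-mediated ring opening, should keep its configuration in acid.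

Compound list
1 | acacetin, 5,7-dihydroxy-2-(4-methoxyphenyl)-4H-chromen-4-one | COc1ccc(-c2cc(=O)c3c(O)cc(O)cc3o2)cc1 | starting material
2 | 5,7-bis(methoxymethoxy)-2-(4-methoxyphenyl)-4H-chromen-4-one | COc1ccc(-c2cc(=O)c3c(OCOC)cc(OCOC)cc3o2)cc1 | intermediate
3 | 8-iodo-5,7-bis(methoxymethoxy)-2-(4-methoxyphenyl)-4H-chromen-4-one | COc1ccc(-c2cc(=O)c3c(OCOC)cc(OCOC)c(I)c3o2)cc1 | intermediate
4 | 3-bromo-4-hydroxybenzaldehyde | O=Cc1ccc(O)c(Br)c1 | starting material
5 | 3-bromo-4-(methoxymethoxy)benzaldehyde | COCOc1ccc(C=O)cc1Br | intermediate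
6 | 4-(methoxymethoxy)-3-(4,4,5,5-tetramethyl-1,3,2-dioxaborolan-2-yl)benzaldehyde | COCOc1ccc(C=O)cc1B1OC(C)(C)C(C)(C)O1 | intermediate
7 | 3-[5,7-bis(methoxymethoxy)-2-(4-methoxyphenyl)-4-oxo-4H-chromen-8-yl]-4-(methoxymethoxy)benzaldehyde | COc1ccc(-c2cc(=O)c3c(OCOC)cc(OCOC)c(-c4cc(C=O)ccc4OCOC)c3o2)cc1 | intermediate
8 | 5-fluororesorcinol (5-fluorobenzene-1,3-diol) | Oc1cc(O)cc(F)c1 | starting material
9 | 1-(2-fluoro-4,6-dihydroxyphenyl)ethan-1-iminium chloride (not isolated) | CC(=[NH2+])c1c(O)cc(O)cc1F.[Cl-] | intermediate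
10 | 1-(2-fluoro-4,6-dihydroxyphenyl)ethan-1-one | CC(=O)c1c(O)cc(O)cc1F | intermediate
11 | 1-[2-fluoro-4,6-bis(methoxymethoxy)phenyl]ethan-1-one | CC(=O)c1c(OCOC)cc(OCOC)cc1F | intermediate
12 | racemic 3-{3-[5,7-bis(methoxymethoxy)-2-(4-methoxyphenyl)-4-oxo-4H-chromen-8-yl]-4-(methoxymethoxy)phenyl}-1-[2-fluoro-4,6-bis(methoxymethoxy)phenyl]-3-hydroxypropan-1-one (not isolated) | COc1ccc(-c2cc(=O)c3c(OCOC)cc(OCOC)c(-c4cc(C(O)CC(=O)c5c(OCOC)cc(OCOC)cc5F)ccc4OCOC)c3o2)cc1 | intermediate
13 | (2E)-3-{3-[5,7-bis(methoxymethoxy)-2-(4-methoxyphenyl)-4-oxo-4H-chromen-8-yl]-4-(methoxymethoxy)phenyl}-1-[2-fluoro-4,6-bis(methoxymethoxy)phenyl]prop-2-en-1-one | COc1ccc(-c2cc(=O)c3c(OCOC)cc(OCOC)c(-c4cc(/C=C/C(=O)c5c(OCOC)cc(OCOC)cc5F)ccc4OCOC)c3o2)cc1 | intermediate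
14 | (3S)-3-{3-[5,7-bis(methoxymethoxy)-2-(4-methoxyphenyl)-4-oxo-4H-chromen-8-yl]-4-(methoxymethoxy)phenyl}-1-[2-fluoro-4,6-bis(methoxymethoxy)phenyl]-3-(4,4,5,5-tetramethyl-1,3,2-dioxaborolan-2-yl)propan-1-one (not isolated) | COc1ccc(-c2cc(=O)c3c(OCOC)cc(OCOC)c(-c4cc([C@@H](B5OC(C)(C)C(C)(C)O5)CC(=O)c5c(OCOC)cc(OCOC)cc5F)ccc4OCOC)c3o2)cc1 | intermediate
15 | (3S)-3-{3-[5,7-bis(methoxymethoxy)-2-(4-methoxyphenyl)-4-oxo-4H-chromen-8-yl]-4-(methoxymethoxy)phenyl}-1-[2-fluoro-4,6-bis(methoxymethoxy)phenyl]-3-hydroxypropan-1-one | COc1ccc(-c2cc(=O)c3c(OCOC)cc(OCOC)c(-c4cc([C@@H](O)CC(=O)c5c(OCOC)cc(OCOC)cc5F)ccc4OCOC)c3o2)cc1 | intermediate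
16 | (2S)-2-{3-[5,7-bis(methoxymethoxy)-2-(4-methoxyphenyl)-4-oxo-4H-chromen-8-yl]-4-(methoxymethoxy)phenyl}-5,7-bis(methoxymethoxy)-2,3-dihydro-4H-chromen-4-one | COc1ccc(-c2cc(=O)c3c(OCOC)cc(OCOC)c(-c4cc([C@@H]5CC(=O)c6c(OCOC)cc(OCOC)cc6O5)ccc4OCOC)c3o2)cc1 | intermediate
17 | 2,3-dihydropodocarpusflavone A, (2S)-2-{3-[5,7-dihydroxy-2-(4-methoxyphenyl)-4-oxo-4H-chromen-8-yl]-4-hydroxyphenyl}-5,7-dihydroxy-2,3-dihydro-4H-chromen-4-one | COc1ccc(-c2cc(=O)c3c(O)cc(O)c(-c4cc([C@@H]5CC(=O)c6c(O)cc(O)cc6O5)ccc4O)c3o2)cc1 | target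

Total step count: 11. Longest linear sequence: 7 steps (steps 1, 2, 5, 8, 9, 10, 11 from acacetin; the branch through steps 3 and 4 is equally long).

Steps most likely to fail

Step 10 (key step). The alkoxide of 15 may fragment by retro-aldol cleavage, or the derived enolate may lose hydroxide by E1cB, faster than ring closure; a reversible retro-aldol step would also erode the configuration, and excess base would open the product flavanone. Fallback: remove the carbonyl before closing the same bond. Setting out from 15, NaBH4 (MeOH–THF, 0 °C) should give the diol (3S)-3-{3-[5,7-bis(methoxymethoxy)-2-(4-methoxyphenyl)-4-oxo-4H-chromen-8-yl]-4-(methoxymethoxy)phenyl}-1-[2-fluoro-4,6-bis(methoxymethoxy)phenyl]propane-1,3-diol F1 as a mixture of C1 epimers, which is immaterial. Its dialkoxide (KOtBu, DMF, 60–80 °C) can undergo neither retro-aldol cleavage nor E1cB loss and should close O1–C8a by intramolecular SNAr on the fluoroarene, still activated inductively by the two meta alkoxy groups, to give the flavan-4-ol (2S)-2-{3-[5,7-bis(methoxymethoxy)-2-(4-methoxyphenyl)-4-oxo-4H-chromen-8-yl]-4-(methoxymethoxy)phenyl}-5,7-bis(methoxymethoxy)chroman-4-ol F2. Only the C2 oxygen can reach C8a, since the C4 oxygen would have to form a four-membered ring. Dess–Martin periodinane (NaHCO3, CH2Cl2, rt) then oxidises the C4 carbinol and the route is rejoined at 16.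

Step 9. Facial selectivity may be poor on the twisted, di-ortho-substituted aroyl enone, and conjugate addition to the electron-rich β-aryl enone may be sluggish. Fallback: set the carbinol by epoxidation and reductive opening. Setting out from 13, Juliá–Colonna epoxidation with poly-D-leucine (urea–hydrogen peroxide, DBU, THF, rt) should give the trans epoxy ketone [(2S,3R)-3-{3-[5,7-bis(methoxymethoxy)-2-(4-methoxyphenyl)-4-oxo-4H-chromen-8-yl]-4-(methoxymethoxy)phenyl}oxiran-2-yl][2-fluoro-4,6-bis(methoxymethoxy)phenyl]methanone F3. Reductive cleavage of the Cα–O bond only ((PhSe)2, NaBH4, AcOH, EtOH–THF, 0 °C) leaves the benzylic C–O bond and its configuration untouched and returns to the route at 15.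

Step 8. In ethanolic hydroxide the activated fluoride may be displaced by ethoxide or hydroxide, the transient aldolate may cyclise prematurely to racemic flavanone, and the pyrone ring of the flavone may be opened. Fallback: a kinetic aldol followed by a separate elimination, with no hydroxide or free aldolate at room temperature. Setting out from 11, deprotonation with LiN(SiMe3)2 (THF, −78 °C), addition of 7 and a cold quench should give the racemic aldol 12, this time isolated. MsCl and Et3N (CH2Cl2, 0 °C) convert it into the mesylate 3-{3-[5,7-bis(methoxymethoxy)-2-(4-methoxyphenyl)-4-oxo-4H-chromen-8-yl]-4-(methoxymethoxy)phenyl}-1-[2-fluoro-4,6-bis(methoxymethoxy)phenyl]-3-oxopropyl methanesulfonate F4, which DBU eliminates to the E-enone, rejoining the route at 13.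

Further compounds
F1 | step 10 | (3S)-3-{3-[5,7-bis(methoxymethoxy)-2-(4-methoxyphenyl)-4-oxo-4H-chromen-8-yl]-4-(methoxymethoxy)phenyl}-1-[2-fluoro-4,6-bis(methoxymethoxy)phenyl]propane-1,3-diol (C1 epimers) | COc1ccc(-c2cc(=O)c3c(OCOC)cc(OCOC)c(-c4cc([C@@H](O)CC(O)c5c(OCOC)cc(OCOC)cc5F)ccc4OCOC)c3o2)cc1
F2 | step 10 | (2S)-2-{3-[5,7-bis(methoxymethoxy)-2-(4-methoxyphenyl)-4-oxo-4H-chromen-8-yl]-4-(methoxymethoxy)phenyl}-5,7-bis(methoxymethoxy)chroman-4-ol (C4 epimers) | COc1ccc(-c2cc(=O)c3c(OCOC)cc(OCOC)c(-c4cc([C@@H]5CC(O)c6c(OCOC)cc(OCOC)cc6O5)ccc4OCOC)c3o2)cc1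
F3 | step 9 | [(2S,3R)-3-{3-[5,7-bis(methoxymethoxy)-2-(4-methoxyphenyl)-4-oxo-4H-chromen-8-yl]-4-(methoxymethoxy)phenyl}oxiran-2-yl][2-fluoro-4,6-bis(methoxymethoxy)phenyl]methanone | COc1ccc(-c2cc(=O)c3c(OCOC)cc(OCOC)c(-c4cc([C@@H]5[C@@H](C(=O)c6c(OCOC)cc(OCOC)cc6F)O5)ccc4OCOC)c3o2)cc1
F4 | step 8 | racemic 3-{3-[5,7-bis(methoxymethoxy)-2-(4-methoxyphenyl)-4-oxo-4H-chromen-8-yl]-4-(methoxymethoxy)phenyl}-1-[2-fluoro-4,6-bis(methoxymethoxy)phenyl]-3-oxopropyl methanesulfonate | COc1ccc(-c2cc(=O)c3c(OCOC)cc(OCOC)c(-c4cc(C(OS(C)(=O)=O)CC(=O)c5c(OCOC)cc(OCOC)cc5F)ccc4OCOC)c3o2)cc1
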